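**Plan**
- Retrosynthesis: remove the tiglate at O-8. Then cut, in one operation, the lactone C12–O6 bond and the C5–C6 bond of the ten-membered carbocycle (equally the nine-membered ring that contains the furanone oxygen). This gives an open-chain aldehyde ester carrying a 5-isopropenyl-3(2H)-furanone, which is cut at C7–C8 (aldol) and at the furanone (C3–O, C1–C2).
- Enabling feature: in the furanone, C1=O, C2=C3 (ring O on C3) and an added C4=C5 bond form a dienone whose terminus C5 is an acceptor, and C6 is a carbonyl carbon. SmI2 joins these two electrophilic carbons reductively, and the C12 ester, 1,4 to C6, traps the new alkoxide as the γ-lactone.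
- Forward order: furanone ring first (from (R)-citramalic acid and 2-methylbut-1-en-3-yne), side chain by a syn aldol with a methylsuccinate thioimide, then carbocycle and lactone together in the reductive ring closure, tiglate last.
- Stereochemistry: C10 from (R)-citramalic acid; C11 from dimethyl (S)-methylsuccinate; C7 and C8 from the auxiliary-controlled syn aldol; C6 from C7 during ring closure (Felkin sense, trans lactone); C4 by thermodynamic protonation (allylic 1,3-strain).

Key step: step 11

Remark (numbering): positions follow germacrane numbering: C1 ketone, C2=C3 furanone alkene, O between C3 and C10, C4 (methyl C15), C5, C6 (lactone O), C7, C8 (ester O), C9, C10 (methyl C14), C11 (methyl C13), C12 lactone carbonyl.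
Remark (assumption): the natural 4S epimer, in which H-4 lies in the furanone plane syn to H-2, is taken to be the thermodynamically preferred C4 epimer of the bicyclic lactone.

**Step 1**
Reactants: 1 (R)-citramalic acid
Product: 2 2-[(4R)-2,2,4-trimethyl-5-oxo-1,3-dioxolan-4-yl]acetic acid
Conditions: 2,2-dimethoxypropane, p-TsOH·H2O (cat.), rt
Reagents that add atoms: 2,2-dimethoxypropane, COC(C)(C)OC
Why: Acid-catalysed dioxolanone formation ties up the tertiary hydroxyl and its neighbouring carboxyl together, leaves only the CH2CO2H group free and does not touch the quaternary stereocentre (C10).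

**Step 2**
Reactants: 2 2-[(4R)-2,2,4-trimethyl-5-oxo-1,3-dioxolan-4-yl]acetic acid
Product: 4 (3R)-3-hydroxy-3-methyloxolan-2-one, via hydroxyethyl dioxolanone 3 (not isolated)
Conditions: BH3·SMe2, THF, 0 °C → rt; MeOH quench; then p-TsOH·H2O (cat.), CH2Cl2, rt
Reagents that add atoms: none
Why: Borane reduces the free carboxylic acid chemoselectively beside the dioxolanone, and the primary alcohol 3 then translactonises under acid (loss of acetone) to the five-membered α-hydroxy lactone.

**Step 3**
Reactants: 4 (3R)-3-hydroxy-3-methyloxolan-2-one, 5 2-methylbut-1-en-3-yne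
Product: 7 (6R)-6,8-dihydroxy-2,6-dimethyloct-1-en-3-yn-5-one, via lithium enynide 6 (not isolated)
Conditions: 5 (3 equiv), n-BuLi (2.9 equiv), THF, −78 °C; then 4, −78 → −30 °C; aq. NH4Cl
Reagents that add atoms: none
Why: Acetylide addition to a lactone stops at the lactolate (the first equivalent deprotonates the tertiary OH), so work-up should release the ring-opened α'-hydroxy ynone with the new C1–C2 bond.

**Step 4**
Reactants: 7 (6R)-6,8-dihydroxy-2,6-dimethyloct-1-en-3-yn-5-one
Product: 8 (2R)-2-(2-hydroxyethyl)-2-methyl-5-(prop-1-en-2-yl)furan-3(2H)-one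
Conditions: (Ph3P)AuCl (5 mol %), AgOTf (5 mol %), toluene, rt
Reagents that add atoms: none
Why: Gold-catalysed 5-endo-dig cycloisomerisation of an α'-hydroxy ynone is the standard entry to 3(2H)-furanones, and only the tertiary hydroxyl can reach C3 through a five-membered ring.

**Step 5**
Reactants: 8 (2R)-2-(2-hydroxyethyl)-2-methyl-5-(prop-1-en-2-yl)furan-3(2H)-one
Product: 9 2-[(2R)-2-methyl-3-oxo-5-(prop-1-en-2-yl)-2,3-dihydrofuran-2-yl]acetaldehyde
Conditions: Dess–Martin periodinane, CH2Cl2, 0 °C → rt; used crude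
Reagents that add atoms: none
Why: Dess–Martin oxidation is base-free, which should spare this aldehyde from β-elimination (opening of the furanone C10–O bond).

**Step 6**
Reactants: 10 dimethyl (2S)-2-methylbutanedioate
Product: 11 (3S)-4-methoxy-3-methyl-4-oxobutanoic acid
Conditions: pig liver esterase, phosphate buffer pH 7 (NaOH, pH-stat), rt; then HCl to pH 2
Reagents that add atoms: water, O
Why: Enzymatic mono-hydrolysis should cleave the unhindered CH2CO2Me ester and leave the α-branched one, at neutral pH so that the C11 stereocentre is not epimerised.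

**Step 7**
Reactants: 11 (3S)-4-methoxy-3-methyl-4-oxobutanoic acid, 12 (4R)-4-benzyl-1,3-thiazolidine-2-thione
Product: 13 methyl (2S)-4-[(4R)-4-benzyl-2-sulfanylidene-1,3-thiazolidin-3-yl]-2-methyl-4-oxobutanoate
Conditions: DCC, DMAP (cat.), CH2Cl2, 0 °C → rt
Reagents that add atoms: none
Why: Carbodiimide (Steglich-type) N-acylation of the thiazolidinethione installs the auxiliary on the C6 carboxyl without touching the methyl ester.

**Step 8**
Reactants: 13 methyl (2S)-4-[(4R)-4-benzyl-2-sulfanylidene-1,3-thiazolidin-3-yl]-2-methyl-4-oxobutanoate, 9 2-[(2R)-2-methyl-3-oxo-5-(prop-1-en-2-yl)-2,3-dihydrofuran-2-yl]acetaldehyde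
Product: 15 methyl (2S,3R,4S)-3-{[(4R)-4-benzyl-2-sulfanylidene-1,3-thiazolidin-3-yl]carbonyl}-4-hydroxy-2-methyl-5-[(2R)-2-methyl-3-oxo-5-(prop-1-en-2-yl)-2,3-dihydrofuran-2-yl]pentanoate, via trichlorotitanium enolate 14 (not isolated)
Conditions: TiCl4 (1.05 equiv), iPr2NEt (1.1 equiv), N-methyl-2-pyrrolidinone (1.1 equiv), CH2Cl2, 0 °C; then 9, −78 °C; aq. NH4Cl
Reagents that add atoms: none
Why: In this titanium-mediated thiazolidinethione aldol (Evans-syn sense), the (Z)-enolate 14 should react through the non-chelated Zimmerman–Traxler chair with the (R)-benzyl group shielding one face, which sets C7 and C8 syn while C11 is a bystander.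

**Step 9**
Reactants: 15 syn-aldol adduct (name as in step 8)
Product: 16 methyl (2S,3R,4S)-3-{[(4R)-4-benzyl-2-sulfanylidene-1,3-thiazolidin-3-yl]carbonyl}-4-[(tert-butyldimethylsilyl)oxy]-2-methyl-5-[(2R)-2-methyl-3-oxo-5-(prop-1-en-2-yl)-2,3-dihydrofuran-2-yl]pentanoate
Conditions: TBSOTf, 2,6-lutidine, CH2Cl2, −78 → 0 °C
Reagents that add atoms: tert-butyldimethylsilyl trifluoromethanesulfonate, CC(C)(C)[Si](C)(C)OS(=O)(=O)C(F)(F)F
Why: Immediate low-temperature silylation of the C8 hydroxyl forestalls its γ-lactonisation onto the C12 ester and removes a β-leaving group from the later aldehyde.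

**Step 10**
Reactants: 16 silyl ether thioimide (name as in step 9)
Product: 17 methyl (2S,3R,4S)-4-[(tert-butyldimethylsilyl)oxy]-3-formyl-2-methyl-5-[(2R)-2-methyl-3-oxo-5-(prop-1-en-2-yl)-2,3-dihydrofuran-2-yl]pentanoate
Conditions: i-Bu2AlH (1.1 equiv), CH2Cl2, −78 °C, 10 min; Rochelle salt
Reagents that add atoms: none
Why: N-Acylthiazolidinethiones are reduced by one equivalent of i-Bu2AlH at −78 °C to the aldehyde through a stable tetrahedral aluminate, much faster than a methyl ester or the hindered vinylogous ester carbonyl.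

**Step 11**
Reactants: 17 methyl (2S,3R,4S)-4-[(tert-butyldimethylsilyl)oxy]-3-formyl-2-methyl-5-[(2R)-2-methyl-3-oxo-5-(prop-1-en-2-yl)-2,3-dihydrofuran-2-yl]pentanoate
Product: 19 (4S,6R,7S,8S,10R,11S)-8-[(tert-butyldimethylsilyl)oxy]-1-oxo-3,10-epoxygermacr-2-en-12,6-olide, via ring-closed hydroxy ester 18 (not isolated)
Conditions: SmI2 (2.5 equiv, 0.1 M in THF), t-BuOH (2.5 equiv), THF, −78 → 0 °C, slow addition of 17 (final 0.003 M); aq. NH4Cl; then DBU (0.2 equiv), CH2Cl2, rt
Reagents that add atoms: none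
Why: Proposed new method: SmI2 transfers one electron to the aldehyde (or to the dienone, with the same outcome), the trivalent-samarium ketyl at C6 adds to the unsubstituted terminus C5 of the 5-isopropenyl-3(2H)-furanone (a vinylogous 1,6-acceptor), a second electron turns the delocalised C4 radical into a samarium dienolate, the C6 alkoxide closes onto the C12 methyl ester (via 18), and the dienolate is protonated at C4. The closest known reaction type is the SmI2 ketyl–olefin (aldehyde–enoate) reductive cyclisation with in situ γ-lactonisation, established for five- to eight-membered rings and simple 1,4-acceptors but not for a dienone terminus or this ring size. The C5–C6 bond closes the nine-membered oxacycle in a 9-endo-trig mode (the same bond completes the ten-membered carbocycle, 10-endo-trig), and the lactone closes by 5-exo-trig acyl substitution. C6 is controlled by the resident C7 centre: with the ketyl oxygen and the ester carbonyl held on the same samarium, C5 can only approach anti to the C8 branch (Felkin sense), which should give the 6,7-trans lactone with 6R configuration. C4 is controlled thermodynamically: it is the γ-carbon of a vinylogous ester, and DBU equilibration should leave the 4S epimer, in which H-4 eclipses C2–H and the methyl group escapes allylic 1,3-strain. The step needs bond formation at C5 rather than at C3 (7-exo) or C1 (pinacol, six-membered) and ring closure rather than simple reduction or dimerisation; C5 is the only unhindered acceptor carbon (C3 is fully substituted, C1 is a deactivated vinylogous ester carbonyl beside quaternary C10), and slow addition at high dilution plus the rigid furanone, which already fixes four of the nine ring atoms, favour cyclisation.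

**Step 12**
Reactants: 19 (4S,6R,7S,8S,10R,11S)-8-[(tert-butyldimethylsilyl)oxy]-1-oxo-3,10-epoxygermacr-2-en-12,6-olide
Product: 20 (4S,6R,7R,8S,10R,11S)-8-hydroxy-1-oxo-3,10-epoxygermacr-2-en-12,6-olide
Conditions: HF·pyridine, pyridine, THF, 0 °C → rt
Reagents that add atoms: none
Why: Buffered HF·pyridine cleaves the secondary silyl ether without base, so C4 and C11 should not epimerise and the free 8-hydroxyl should not translactonise.

**Step 13**
Reactants: 20 (4S,6R,7R,8S,10R,11S)-8-hydroxy-1-oxo-3,10-epoxygermacr-2-en-12,6-olide, 21 tigloyl chloride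
Product: 22 (4S,6R,7S,8S,10R,11S)-1-oxo-3,10-epoxygermacr-2-en-12,6-olid-8-yl (2E)-2-methylbut-2-enoate (target)
Conditions: 21 (3 equiv), Et3N, DMAP, CH2Cl2, 0 °C → rt
Reagents that add atoms: none
Why: DMAP-catalysed acylation of the secondary alcohol with the acid chloride should give the tiglate, whose (E) geometry is configurationally stable under these conditions.

**Compound list**
1 | (R)-citramalic acid, (2R)-2-hydroxy-2-methylbutanedioic acid | C[C@@](O)(CC(=O)O)C(=O)O | starting material
2 | 2-[(4R)-2,2,4-trimethyl-5-oxo-1,3-dioxolan-4-yl]acetic acid | OC(=O)C[C@@]1(C)OC(C)(C)OC1=O | intermediate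
3 | (5R)-5-(2-hydroxyethyl)-2,2,5-trimethyl-1,3-dioxolan-4-one (not isolated) | OCC[C@@]1(C)OC(C)(C)OC1=O | intermediate
4 | (3R)-3-hydroxy-3-methyloxolan-2-one | O=C1OCC[C@@]1(C)O | intermediate
5 | 2-methylbut-1-en-3-yne | C=C(C)C#C | starting material
6 | lithium 3-methylbut-3-en-1-yn-1-ide (not isolated) | [Li]C#CC(C)=C | intermediate
7 | (6R)-6,8-dihydroxy-2,6-dimethyloct-1-en-3-yn-5-one | OCC[C@@](C)(O)C(=O)C#CC(C)=C | intermediate
8 | (2R)-2-(2-hydroxyethyl)-2-methyl-5-(prop-1-en-2-yl)furan-3(2H)-one | OCC[C@@]1(C)OC(=CC1=O)C(C)=C | intermediate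
9 | 2-[(2R)-2-methyl-3-oxo-5-(prop-1-en-2-yl)-2,3-dihydrofuran-2-yl]acetaldehyde | O=CC[C@@]1(C)OC(=CC1=O)C(C)=C | intermediate
10 | dimethyl (2S)-2-methylbutanedioate | COC(=O)C[C@H](C)C(=O)OC | starting material
11 | (3S)-4-methoxy-3-methyl-4-oxobutanoic acid | OC(=O)C[C@H](C)C(=O)OC | intermediate
12 | (4R)-4-benzyl-1,3-thiazolidine-2-thione | S=C1N[C@H](Cc2ccccc2)CS1 | starting material
13 | methyl (2S)-4-[(4R)-4-benzyl-2-sulfanylidene-1,3-thiazolidin-3-yl]-2-methyl-4-oxobutanoate | COC(=O)[C@@H](C)CC(=O)N1[C@H](Cc2ccccc2)CSC1=S | intermediate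
14 | (Z)-trichlorotitanium enolate of 13 (not isolated) | COC(=O)[C@@H](C)/C=C(\O[Ti](Cl)(Cl)Cl)N1[C@H](Cc2ccccc2)CSC1=S | intermediate
15 | methyl (2S,3R,4S)-3-{[(4R)-4-benzyl-2-sulfanylidene-1,3-thiazolidin-3-yl]carbonyl}-4-hydroxy-2-methyl-5-[(2R)-2-methyl-3-oxo-5-(prop-1-en-2-yl)-2,3-dihydrofuran-2-yl]pentanoate | O[C@@H](C[C@@]1(C)OC(=CC1=O)C(C)=C)[C@H](C(=O)N2[C@H](Cc3ccccc3)CSC2=S)[C@H](C)C(=O)OC | intermediate
16 | tert-butyldimethylsilyl ether of 15 at O-8 | CC(C)(C)[Si](C)(C)O[C@@H](C[C@@]1(C)OC(=CC1=O)C(C)=C)[C@H](C(=O)N2[C@H](Cc3ccccc3)CSC2=S)[C@H](C)C(=O)OC | intermediate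
17 | methyl (2S,3R,4S)-4-[(tert-butyldimethylsilyl)oxy]-3-formyl-2-methyl-5-[(2R)-2-methyl-3-oxo-5-(prop-1-en-2-yl)-2,3-dihydrofuran-2-yl]pentanoate | CC(C)(C)[Si](C)(C)O[C@@H](C[C@@]1(C)OC(=CC1=O)C(C)=C)[C@H](C=O)[C@H](C)C(=O)OC | intermediate
18 | methyl (4S,6R,7S,8S,10R,11S)-8-[(tert-butyldimethylsilyl)oxy]-6-hydroxy-1-oxo-3,10-epoxygermacr-2-en-12-oate, present as its trivalent-samarium alkoxide (not isolated) | CC(C)(C)[Si](C)(C)O[C@H]1C[C@@]2(C)OC(=CC2=O)[C@@H](C)C[C@@H](O)[C@@H]1[C@H](C)C(=O)OC | intermediate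
19 | (4S,6R,7S,8S,10R,11S)-8-[(tert-butyldimethylsilyl)oxy]-1-oxo-3,10-epoxygermacr-2-en-12,6-olide (furanone-bridged ten-membered carbocycle, trans-fused γ-lactone) | CC(C)(C)[Si](C)(C)O[C@H]1C[C@@]2(C)OC(=CC2=O)[C@@H](C)C[C@H]2OC(=O)[C@@H](C)[C@H]12 | intermediate
20 | (4S,6R,7R,8S,10R,11S)-8-hydroxy-1-oxo-3,10-epoxygermacr-2-en-12,6-olide | O[C@H]1C[C@@]2(C)OC(=CC2=O)[C@@H](C)C[C@H]2OC(=O)[C@@H](C)[C@H]12 | intermediate
21 | tigloyl chloride, (2E)-2-methylbut-2-enoyl chloride | C/C=C(\C)C(=O)Cl | starting material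
22 | (4S,6R,7S,8S,10R,11S)-1-oxo-3,10-epoxygermacr-2-en-12,6-olid-8-yl (2E)-2-methylbut-2-enoate | C/C=C(\C)C(=O)O[C@H]1C[C@@]2(C)OC(=CC2=O)[C@@H](C)C[C@H]2OC(=O)[C@@H](C)[C@H]12 | target

**Totals and risks**
Total steps: 13. Longest linear sequence: 11 (steps 1–5, then 8–13); steps 6–7 form the side branch.

Steps most likely to fail:

1. Step 11 (Proposed new method). The ketyl or the reduced dienone may be protonated before the C–C bond forms (simple reduction). Intermolecular pinacol coupling may outrun the nine-membered closure, the bond may form at C1 or C3 instead of C5, or facial selectivity at C6 may be poor. Fallback, from 17 back to 19, known chemistry: aldehyde 17 would be treated with vinylmagnesium bromide and CeCl3 (THF, −78 °C). Felkin–Anh addition and closure of the magnesium alkoxide onto the methyl ester should give the vinyl lactone F1. Ring-closing metathesis of F1 between the vinyl and isopropenyl groups (second-generation Hoveyda–Grubbs catalyst, toluene, 80 °C, high dilution) would close the ten-membered ring at C4=C5 instead and give the (4Z)-dienone lactone F2. Conjugate (1,6) hydride delivery to F2 with [(Ph3P)CuH]6 (benzene, rt), followed by DBU equilibration at C4, should give 19.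

2. Step 8. The aldehyde may undergo β-elimination (opening of the furanone) under amine and Lewis acid, and facial selectivity may erode if the ester carbonyl coordinates to titanium. Fallback, from 11 and 9 back to 17: acid 11 would be coupled (pivaloyl chloride, Et3N; then lithiated (4R)-4-benzyl-1,3-oxazolidin-2-one) to the oxazolidinone imide F3. Its dibutylboron (Z)-enolate (Bu2BOTf, iPr2NEt, CH2Cl2, −78 °C) has no free coordination site for the ester and should add to 9 through the closed boron chair to give the Evans-syn adduct F4. Transamination (Me3Al, MeNHOMe·HCl, CH2Cl2, −10 °C) would give the hydroxy Weinreb amide F5, silylation (TBSOTf, 2,6-lutidine) the silyl ether Weinreb amide F6, and reduction with Cp2Zr(H)Cl (THF, rt) aldehyde 17.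

3. Step 10. Hydride may also be delivered to the methyl ester or the furanone carbonyl (over-reduction) while the thioimide is reduced. Fallback, from 16 back to 17: thioimide 16 would be opened with morpholine (CH2Cl2, rt) to the morpholine amide F7, which is reduced with Cp2Zr(H)Cl (THF, rt). The zirconium hemiaminal formed cannot be reduced further and releases aldehyde 17 only on work-up, and esters are not attacked.

**Further compounds**
F1 | step 11 | (3S,4S,5R)-4-{(1S)-1-[(tert-butyldimethylsilyl)oxy]-2-[(2R)-2-methyl-3-oxo-5-(prop-1-en-2-yl)-2,3-dihydrofuran-2-yl]ethyl}-5-ethenyl-3-methyloxolan-2-one | CC(C)(C)[Si](C)(C)O[C@@H](C[C@@]2(C)OC(=CC2=O)C(C)=C)[C@@H]1[C@@H](C=C)OC(=O)[C@H]1C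
F2 | step 11 | (4Z,6R,7S,8S,10R,11S)-8-[(tert-butyldimethylsilyl)oxy]-1-oxo-3,10-epoxygermacra-2,4-dien-12,6-olide | CC(C)(C)[Si](C)(C)O[C@H]1C[C@@]2(C)OC(=CC2=O)/C(C)=C\[C@H]2OC(=O)[C@@H](C)[C@H]12
F3 | step 8 | methyl (2S)-4-[(4R)-4-benzyl-2-oxo-1,3-oxazolidin-3-yl]-2-methyl-4-oxobutanoate | COC(=O)[C@@H](C)CC(=O)N1[C@H](Cc2ccccc2)COC1=O
F4 | step 8 | methyl (2S,3R,4S)-3-{[(4R)-4-benzyl-2-oxo-1,3-oxazolidin-3-yl]carbonyl}-4-hydroxy-2-methyl-5-[(2R)-2-methyl-3-oxo-5-(prop-1-en-2-yl)-2,3-dihydrofuran-2-yl]pentanoate | O[C@@H](C[C@@]1(C)OC(=CC1=O)C(C)=C)[C@H](C(=O)N2[C@H](Cc3ccccc3)COC2=O)[C@H](C)C(=O)OC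
F5 | step 8 | methyl (2S,3R,4S)-4-hydroxy-3-[methoxy(methyl)carbamoyl]-2-methyl-5-[(2R)-2-methyl-3-oxo-5-(prop-1-en-2-yl)-2,3-dihydrofuran-2-yl]pentanoate | O[C@@H](C[C@@]1(C)OC(=CC1=O)C(C)=C)[C@H](C(=O)N(C)OC)[C@H](C)C(=O)OC
F6 | step 8 | methyl (2S,3R,4S)-4-[(tert-butyldimethylsilyl)oxy]-3-[methoxy(methyl)carbamoyl]-2-methyl-5-[(2R)-2-methyl-3-oxo-5-(prop-1-en-2-yl)-2,3-dihydrofuran-2-yl]pentanoate | CC(C)(C)[Si](C)(C)O[C@@H](C[C@@]1(C)OC(=CC1=O)C(C)=C)[C@H](C(=O)N(C)OC)[C@H](C)C(=O)OC
F7 | step 10 | methyl (2S,3R,4S)-4-[(tert-butyldimethylsilyl)oxy]-2-methyl-3-(morpholine-4-carbonyl)-5-[(2R)-2-methyl-3-oxo-5-(prop-1-en-2-yl)-2,3-dihydrofuran-2-yl]pentanoate | CC(C)(C)[Si](C)(C)O[C@@H](C[C@@]1(C)OC(=CC1=O)C(C)=C)[C@H](C(=O)N2CCOCC2)[C@H](C)C(=O)OC
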